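A direct plan would follow the likely biogenesis: O4-alkylation of the silylated 4,7-dihydroxycoumarin A1 with the furan-bearing farnesyl chain would give the allyl vinyl ether A2, a [3,3] shift would move the chain to C3 with allylic inversion (A3), and alkaline lactone opening with loss of CO2 would leave the ketone. Its weakest steps would be: (a) the shift of A2 to A3, which would have to be enantioselective although no catalyst is known for 4-allyloxycoumarins and the thermal reaction is racemic; (b) the SeO2 allylic oxidation needed to functionalise the terminal methyl group of the terpenoid chain, which would over-oxidise and stop at moderate conversion; (c) the alkylation of the ambident A1, where C3 and O2 would compete with O4.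

The route rests on the C1–C2 disconnection (octenone numbering, C1 = C=O) next to the quaternary carbon C3 and reads the array CH2=CH–C3–C2H2 as the open form of a cyclopropylmethyl unit. The key step turns an enantiopure cyclopropylmethyl iodide into a (cyclopropylmethyl)lithium, whose strain-driven opening to the primary homoallyllithium unveils the vinyl group and the acyclic quaternary centre at once; acylation by a resorcylic Weinreb amide then forms the aryl ketone. The centre itself comes from a directed Simmons–Smith reaction on a C6 dienol, and the furan chain enters by B-alkyl Suzuki coupling, so no enantioselective sigmatropic shift, no allylic oxidation and no coumarin alkylation is needed.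

Key step: step 10

Remark: 4-methylfuran-2-carbaldehyde and (2E)-3-methylpent-2-en-4-yn-1-ol are taken as purchasable; the facial sense of step 5 is assigned by analogy with cinnamyl alcohol, for which the (4R,5R)-dioxaborolane is known to give the (1S,2S)-cyclopropylmethanol.

Step 1
Reactants: 1 4-methylfuran-2-carbaldehyde
Product: 2 (4-methylfuran-2-yl)methanol
Conditions: NaBH4 (0.6 equiv), MeOH, 0 °C
Reagents that add atoms: none
Why: Borohydride 1,2-reduction of the aldehyde to the primary alcohol; the furan ring is inert and no stereocentre is formed.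

Step 2
Reactants: 2 (4-methylfuran-2-yl)methanol
Product: 4 4-methyl-2-(prop-2-yn-1-yl)furan, via furfuryl chloride 3 (not isolated)
Conditions: SOCl2 (1.05 equiv), pyridine (1.1 equiv), Et2O, −20 °C; cold filtrate added to HC≡CMgBr (3 equiv), CuCl (10 mol%), THF, 0 °C → rt
Reagents that add atoms: ethynylmagnesium bromide, C#C[Mg]Br
Why: Chlorodehydroxylation gives the reactive furfuryl chloride, which is used at once in a copper-catalysed SN2 alkynylation by the ethynyl Grignard reagent (Grignard cross-coupling of a benzylic-type halide), the excess of acetylide suppressing double alkylation; no stereocentre is formed.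

Step 3
Reactants: 4 4-methyl-2-(prop-2-yn-1-yl)furan
Product: 6 2-[(2E)-3-iodo-2-methylprop-2-en-1-yl]-4-methylfuran, via alkenylalane 5 (not isolated)
Conditions: Me3Al (2.0 equiv), Cp2ZrCl2 (0.25 equiv), (CH2Cl)2, 0 °C → rt; then I2 (1.2 equiv), THF, −30 °C
Reagents that add atoms: trimethylaluminium, C[Al](C)C; iodine, II
Why: Negishi zirconium-catalysed carboalumination adds Me and Al syn across the terminal alkyne with the methyl group on the internal carbon, and iodinolysis of the C–Al bond with retention gives the (E)-iodide, which fixes the C6=C7 geometry of the target.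

Step 4
Reactants: 7 (2E)-3-methylpent-2-en-4-yn-1-ol
Product: 8 (2E)-3-methylpenta-2,4-dien-1-ol
Conditions: H2 (1 atm), Pd/CaCO3 poisoned with Pb(OAc)2, quinoline, pentane/Et2O, rt, stopped after 1 equiv H2
Reagents that add atoms: none
Why: Lindlar semihydrogenation: the poisoned palladium catalyst adds one equivalent of H2 to the terminal alkyne and stops at the vinyl group, leaving the (E)-trisubstituted alkene and the allylic alcohol intact.

Step 5
Reactants: 8 (2E)-3-methylpenta-2,4-dien-1-ol
Product: 9 [(1R,2S)-2-ethenyl-2-methylcyclopropyl]methanol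
Conditions: Et2Zn (2.2 equiv), CH2I2 (4.4 equiv), DME (2.2 equiv), CH2Cl2, −10 °C; then 8 and (4S,5S)-2-butyl-N,N,N′,N′-tetramethyl-1,3,2-dioxaborolane-4,5-dicarboxamide (1.2 equiv), −10 °C → rt; aq. NH4Cl, then aq. KOH wash
Reagents that add atoms: diiodomethane, ICI
Why: Charette asymmetric Simmons–Smith cyclopropanation: the zinc alkoxide of 8 is bound by the chiral dioxaborolane, which directs stereospecific syn transfer of CH2 from the zinc carbenoid to one face of the allylic alkene only (the remote vinyl group is not directed and stays), so the E geometry places vinyl trans to CH2OH and the (4S,5S) ligand should set C1 as (R) and the quaternary C2 as (S), the arrangement that becomes (3R) in the target.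

Step 6
Reactants: 9 [(1R,2S)-2-ethenyl-2-methylcyclopropyl]methanol; 6 2-[(2E)-3-iodo-2-methylprop-2-en-1-yl]-4-methylfuran
Product: 11 {(1R,2R)-2-methyl-2-[(3E)-4-methyl-5-(4-methylfuran-2-yl)pent-3-en-1-yl]cyclopropyl}methanol, via alkylborane 10 (not isolated)
Conditions: 9-BBN (2.2 equiv B–H), THF, 0 °C → rt; then 6 (1.0 equiv), Pd(dppf)Cl2 (5 mol%), AsPh3 (5 mol%), Cs2CO3 (3 equiv), DMF/H2O, rt, dark
Reagents that add atoms: none
Why: B-alkyl Suzuki–Miyaura coupling: 9-BBN adds anti-Markovnikov to the vinyl group (a second equivalent is consumed by the hydroxyl group), the primary alkyl group is transferred from boron to palladium under aqueous base and couples with the alkenyl iodide with retention of the E geometry; the cyclopropane stereocentres are not touched (the descriptor of C2 changes to R only because the priorities change).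

Step 7
Reactants: 11 {(1R,2R)-2-methyl-2-[(3E)-4-methyl-5-(4-methylfuran-2-yl)pent-3-en-1-yl]cyclopropyl}methanol
Product: 12 2-{(2E)-5-[(1R,2R)-2-(iodomethyl)-1-methylcyclopropyl]-2-methylpent-2-en-1-yl}-4-methylfuran
Conditions: PPh3 (1.3 equiv), I2 (1.3 equiv), imidazole (2.5 equiv), CH2Cl2, 0 °C, dark; used at once
Reagents that add atoms: iodine, II
Why: Appel-type iodination: SN2 displacement of the alkoxyphosphonium ion by iodide at the primary carbon under buffered, non-ionising conditions, which avoids cyclopropylcarbinyl cation rearrangement; furan and alkene are spectators.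

Step 8
Reactants: 13 methyl 2,4-dihydroxybenzoate
Product: 14 methyl 2,4-bis[(tert-butyldimethylsilyl)oxy]benzoate
Conditions: TBSCl (2.4 equiv), imidazole (3 equiv), DMF, rt
Reagents that add atoms: tert-butyldimethylsilyl chloride, CC(C)(C)[Si](C)(C)Cl
Why: Silyl ether formation protects both phenols, imidazole being basic enough to break the hydrogen bond of the 2-OH group to the ester.

Step 9
Reactants: 14 methyl 2,4-bis[(tert-butyldimethylsilyl)oxy]benzoate
Product: 15 2,4-bis[(tert-butyldimethylsilyl)oxy]-N-methoxy-N-methylbenzamide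
Conditions: MeNH(OMe)·HCl (1.5 equiv), i-PrMgCl (3.0 equiv), THF, −20 → 0 °C
Reagents that add atoms: N,O-dimethylhydroxylamine hydrochloride, CNOC.Cl
Why: Direct conversion of the ester into the Weinreb amide by nucleophilic acyl substitution with the chloromagnesium amide made in the flask; aryl silyl ethers are stable to the Grignard base at this temperature.

Step 10
Reactants: 12 2-{(2E)-5-[(1R,2R)-2-(iodomethyl)-1-methylcyclopropyl]-2-methylpent-2-en-1-yl}-4-methylfuran; 15 2,4-bis[(tert-butyldimethylsilyl)oxy]-N-methoxy-N-methylbenzamide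
Product: 19 (3R,6E)-1-{2,4-bis[(tert-butyldimethylsilyl)oxy]phenyl}-3-ethenyl-3,7-dimethyl-8-(4-methylfuran-2-yl)oct-6-en-1-one, via cyclopropylmethyllithium 16 (not isolated), via homoallyllithium 17 (not isolated), via lithium hemiaminal alkoxide 18 (not isolated)
Conditions: 12 added to t-BuLi (2.05 equiv), Et2O/pentane, −78 °C, 20 min, then −40 °C, 20 min; 15 (1.1 equiv) in THF, −78 → 0 °C; aq. NH4Cl
Reagents that add atoms: none
Why: Iodine–lithium exchange with two equivalents of t-BuLi (the second destroys t-BuI) gives the (cyclopropylmethyl)lithium 16, which undergoes the polar cyclopropylcarbinyl-to-homoallyl rearrangement: the ring bond from the carbinyl carbon to the ring CH2 breaks with relief of about 27 kcal/mol of strain, so that the former CH–CH2I unit becomes the vinyl group and the ring CH2 becomes the CH2Li carbon (C2 of the target) on the now acyclic quaternary carbon C3. The closest known reaction types are the regioselective opening of substituted (cyclopropylmethyl)lithiums made from their iodides and the Weinreb ketone synthesis, in which 17 adds once to 15 to give the chelated tetrahedral adduct 18 that releases the ketone only on work-up. No ring is closed (the three-membered ring is opened) and no new stereocentre is formed: none of the four bonds of C3 is broken, so its configuration, set in step 5, is carried over unchanged and becomes (R) in 19. The step needs cleavage of the bond to the ring CH2 and not of the bond to the quaternary carbon, which is secured because the alternative would place the charge on a tertiary carbon with only alkyl substituents whereas the expected path gives a primary alkyllithium; it also needs the exchange to outrun proton transfer from the furan C5–H, which should hold at −78 °C in ether/pentane. Carbolithiation of the C6=C7 alkene is not expected because it would create a tertiary alkyllithium, and a radical opening (which would go towards the tertiary carbon) is avoided by using the iodide with t-BuLi at low temperature.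

Step 11
Reactants: 19 (3R,6E)-1-{2,4-bis[(tert-butyldimethylsilyl)oxy]phenyl}-3-ethenyl-3,7-dimethyl-8-(4-methylfuran-2-yl)oct-6-en-1-one
Product: 20 (3R,6E)-1-(2,4-dihydroxyphenyl)-3-ethenyl-3,7-dimethyl-8-(4-methylfuran-2-yl)oct-6-en-1-one
Conditions: TBAF (2.5 equiv), AcOH (2.5 equiv), THF, 0 °C
Reagents that add atoms: none
Why: Fluoride-induced cleavage of the two aryl silyl ethers, buffered with acetic acid; the quaternary centre has no acidic hydrogen and cannot epimerise, and furan and alkenes are inert.

**Compound list**
1 | 4-methylfuran-2-carbaldehyde | O=Cc1cc(C)co1 | starting material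
2 | (4-methylfuran-2-yl)methanol | OCc1cc(C)co1 | intermediate
3 | 2-(chloromethyl)-4-methylfuran | ClCc1cc(C)co1 | intermediate
4 | 4-methyl-2-(prop-2-yn-1-yl)furan | C#CCc1cc(C)co1 | intermediate
5 | dimethyl[(1E)-2-methyl-3-(4-methylfuran-2-yl)prop-1-en-1-yl]alumane | C[Al](C)/C=C(\C)Cc1cc(C)co1 | intermediate
6 | 2-[(2E)-3-iodo-2-methylprop-2-en-1-yl]-4-methylfuran | I/C=C(\C)Cc1cc(C)co1 | intermediate
7 | (2E)-3-methylpent-2-en-4-yn-1-ol | C#C/C(C)=C/CO | starting material
8 | (2E)-3-methylpenta-2,4-dien-1-ol | C=C/C(C)=C/CO | intermediate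
9 | [(1R,2S)-2-ethenyl-2-methylcyclopropyl]methanol | OC[C@@H]1C[C@@]1(C)C=C | intermediate
10 | 9-{2-[(1R,2R)-2-{[(9-borabicyclo[3.3.1]nonan-9-yl)oxy]methyl}-1-methylcyclopropyl]ethyl}-9-borabicyclo[3.3.1]nonane | C1CCC2CCCC1B2OC[C@@H]3C[C@@]3(C)CCB4C5CCCC4CCC5 | intermediate
11 | {(1R,2R)-2-methyl-2-[(3E)-4-methyl-5-(4-methylfuran-2-yl)pent-3-en-1-yl]cyclopropyl}methanol | OC[C@@H]1C[C@@]1(C)CC/C=C(\C)Cc1cc(C)co1 | intermediate
12 | 2-{(2E)-5-[(1R,2R)-2-(iodomethyl)-1-methylcyclopropyl]-2-methylpent-2-en-1-yl}-4-methylfuran | IC[C@@H]1C[C@@]1(C)CC/C=C(\C)Cc1cc(C)co1 | intermediate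
13 | methyl 2,4-dihydroxybenzoate | COC(=O)c1ccc(O)cc1O | starting material
14 | methyl 2,4-bis[(tert-butyldimethylsilyl)oxy]benzoate | COC(=O)c1ccc(O[Si](C)(C)C(C)(C)C)cc1O[Si](C)(C)C(C)(C)C | intermediate
15 | 2,4-bis[(tert-butyldimethylsilyl)oxy]-N-methoxy-N-methylbenzamide | CON(C)C(=O)c1ccc(O[Si](C)(C)C(C)(C)C)cc1O[Si](C)(C)C(C)(C)C | intermediate
16 | ({(1R,2R)-2-methyl-2-[(3E)-4-methyl-5-(4-methylfuran-2-yl)pent-3-en-1-yl]cyclopropyl}methyl)lithium | [Li]C[C@@H]1C[C@@]1(C)CC/C=C(\C)Cc1cc(C)co1 | intermediate
17 | [(2S,5E)-2-ethenyl-2,6-dimethyl-7-(4-methylfuran-2-yl)hept-5-en-1-yl]lithium | [Li]C[C@](C)(C=C)CC/C=C(\C)Cc1cc(C)co1 | intermediate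
18 | lithium (3R,6E)-1-{2,4-bis[(tert-butyldimethylsilyl)oxy]phenyl}-3-ethenyl-1-[methoxy(methyl)amino]-3,7-dimethyl-8-(4-methylfuran-2-yl)oct-6-en-1-olate (C1 epimers) | [Li]OC(N(C)OC)(C[C@](C)(C=C)CC/C=C(\C)Cc1cc(C)co1)c1ccc(O[Si](C)(C)C(C)(C)C)cc1O[Si](C)(C)C(C)(C)C | intermediate
19 | (3R,6E)-1-{2,4-bis[(tert-butyldimethylsilyl)oxy]phenyl}-3-ethenyl-3,7-dimethyl-8-(4-methylfuran-2-yl)oct-6-en-1-one | C=C[C@](C)(CC/C=C(\C)Cc1cc(C)co1)CC(=O)c1ccc(O[Si](C)(C)C(C)(C)C)cc1O[Si](C)(C)C(C)(C)C | intermediate
20 | (3R,6E)-1-(2,4-dihydroxyphenyl)-3-ethenyl-3,7-dimethyl-8-(4-methylfuran-2-yl)oct-6-en-1-one | C=C[C@](C)(CC/C=C(\C)Cc1cc(C)co1)CC(=O)c1ccc(O)cc1O | target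

Total step count: 11. Longest linear sequence: 7 steps (steps 1, 2, 3, 6, 7, 10, 11).

Steps most likely to fail:

Step 10 (key step). The alkyllithium 17 may be consumed by proton transfer (from the furan C5–H, from the doubly allylic C8–H2, or by elimination at the N–OMe group of 15) before the slow acyl transfer to the hindered, electron-rich amide is complete. The fallback sets out from 12 and 15: 15 would be reduced with DIBAL-H (THF, −78 °C) to 2,4-bis[(tert-butyldimethylsilyl)oxy]benzaldehyde F1. Lithium reagent 17, made from 12 as before, would be trapped at −78 °C with this far more electrophilic aldehyde to give (3R,6E)-1-{2,4-bis[(tert-butyldimethylsilyl)oxy]phenyl}-3-ethenyl-3,7-dimethyl-8-(4-methylfuran-2-yl)oct-6-en-1-ol F2 as both C1 epimers. Oxidation of this benzylic alcohol with MnO2 (CH2Cl2, rt) would rejoin the route at 19.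

Step 6. Hydroboration of the neopentyl-type vinyl group next to a free hydroxyl group may be slow or incomplete, and the alkylborane may be lost by protodeboronation during the coupling. The fallback sets out from 8 and 6 and reverses the order of coupling and ring formation. The terminal vinyl group of the diene 8 would be hydroborated with 9-BBN to 9-[(3E)-5-(9-borabicyclo[3.3.1]nonan-9-yloxy)-3-methylpent-3-en-1-yl]-9-borabicyclo[3.3.1]nonane F3, which would be coupled with 6 under the conditions of step 6 to give (2E,6E)-3,7-dimethyl-8-(4-methylfuran-2-yl)octa-2,6-dien-1-ol F4. Cyclopropanation of this geraniol-type alcohol under the conditions of step 5 (same ligand, same facial sense) would rejoin the route at 11.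

Step 2. The furfuryl chloride 3 may polymerise before it couples, and the basic acetylide may isomerise the skipped enyne 4 to the allene. The fallback sets out from 1: the aldehyde would be homologated by Wittig reaction with Ph3P=CHOMe to 2-(2-methoxyethenyl)-4-methylfuran F5 (E/Z mixture), which would be hydrolysed with aqueous oxalic acid to (4-methylfuran-2-yl)acetaldehyde F6. Seyferth–Gilbert homologation with the Ohira–Bestmann reagent (K2CO3, MeOH, 0 °C) would rejoin the route at 4.

**Further compounds**
F1 | step 10 | 2,4-bis[(tert-butyldimethylsilyl)oxy]benzaldehyde | O=Cc1ccc(O[Si](C)(C)C(C)(C)C)cc1O[Si](C)(C)C(C)(C)C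
F2 | step 10 | (3R,6E)-1-{2,4-bis[(tert-butyldimethylsilyl)oxy]phenyl}-3-ethenyl-3,7-dimethyl-8-(4-methylfuran-2-yl)oct-6-en-1-ol (C1 epimers) | C=C[C@](C)(CC/C=C(\C)Cc1cc(C)co1)CC(O)c1ccc(O[Si](C)(C)C(C)(C)C)cc1O[Si](C)(C)C(C)(C)C
F3 | step 6 | 9-[(3E)-5-(9-borabicyclo[3.3.1]nonan-9-yloxy)-3-methylpent-3-en-1-yl]-9-borabicyclo[3.3.1]nonane | C1CCC2CCCC1B2OC/C=C(\C)CCB3C4CCCC3CCC4
F4 | step 6 | (2E,6E)-3,7-dimethyl-8-(4-methylfuran-2-yl)octa-2,6-dien-1-ol | OC/C=C(\C)CC/C=C(\C)Cc1cc(C)co1
F5 | step 2 | 2-(2-methoxyethenyl)-4-methylfuran (E/Z mixture) | COC=Cc1cc(C)co1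
F6 | step 2 | (4-methylfuran-2-yl)acetaldehyde | O=CCc1cc(C)co1
A1 | direct plan | 7-[(tert-butyldimethylsilyl)oxy]-4-hydroxy-2H-chromen-2-one | O=C1C=C(O)c2ccc(O[Si](C)(C)C(C)(C)C)cc2O1
A2 | direct plan | 7-[(tert-butyldimethylsilyl)oxy]-4-{[(2E,6E)-3,7-dimethyl-8-(4-methylfuran-2-yl)octa-2,6-dien-1-yl]oxy}-2H-chromen-2-one | O=C1C=C(OC/C=C(\C)CC/C=C(\C)Cc2cc(C)co2)c2ccc(O[Si](C)(C)C(C)(C)C)cc2O1
A3 | direct plan | 7-[(tert-butyldimethylsilyl)oxy]-4-hydroxy-3-[(3S,6E)-3,7-dimethyl-8-(4-methylfuran-2-yl)octa-1,6-dien-3-yl]-2H-chromen-2-one | C=C[C@](C)(CC/C=C(\C)Cc1cc(C)co1)C1=C(O)c2ccc(O[Si](C)(C)C(C)(C)C)cc2OC1=O
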